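**Retrosynthetic overview**

1. The target is disconnected at C12=C13 (Wittig) into a C12 aldehyde and a succinimide phosphorus ylide; the aldehyde comes from a bicyclic C9 ester by one-carbon homologation and adjustment of C7/C8/C17 (enone, reduction, acetate).
2. The bicyclic ester comes from an acyclic triene by an intramolecular Diels–Alder reaction that makes the ring-fusion bond C5–C10 and the bond C8–C9 in one operation, closing rings A and B and setting C5, C9 and C10 from the single C2–Cl stereocentre.
3. Enabling feature: ring B (C5–C10) carries oxygen at C7, the exocyclic carbon C17 on C8 and the side chain on C9, so it is the retron of a 2-silyloxydiene C5=C6–C7(OSi)=C8–C17 adding to an (E)-C9=C10 enoate; ring A atoms C1–C4 (gem-dimethyl C4, equatorial Cl on C2) are the four-atom tether between the two fusion carbons.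
4. The triene comes from cross-metathesis of a chloro-dienoate with a vinyl ketone, then silyl enol ether formation; the chloro-dienoate comes from (R)-epichlorohydrin (reverse prenylation, acetylide opening, chlorination with inversion, carboalumination).
5. Ring order: rings A and B are formed together in the key step; the preformed succinimide ring is attached last.

Key step: step 9

Remark: positions are given in labdane numbering (decalin C1–C10, gem-dimethyl on C4, angular methyl on C10, C17 on C8, side chain C11–C16 on C9; β = face of the angular methyl, α = opposite face); all bicyclic compounds have 5α-H, 10β-CH3 and a 9β side chain; TBS = tert-butyldimethylsilyl.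

**Step 1**
Reactants: 1 (R)-epichlorohydrin
Product: 3 (2R)-2-(2,2-dimethylbut-3-en-1-yl)oxirane, via chlorohydrin 2 (not isolated)
Conditions: prenylMgCl (1.2 equiv), THF, −30 → 0 °C; then aq. NaOH (2 M), Et2O, rt
Reagents that add atoms: prenylmagnesium chloride (3-methylbut-2-en-1-ylmagnesium chloride), CC(C)=CC[Mg]Cl
Why: Copper-free addition of the allylic Grignard reagent to the unsubstituted epoxide carbon should occur through its γ-terminus (SE2′ allylic transposition), which builds the quaternary C4 with its vinyl group, and hydroxide then closes chlorohydrin 2 to the epoxide by intramolecular Williamson displacement; the C2–O bond of 1 is never broken, so its configuration is carried into 3.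

**Step 2**
Reactants: 3 (2R)-2-(2,2-dimethylbut-3-en-1-yl)oxirane
Product: 4 (4S)-6,6-dimethyloct-7-en-1-yn-4-ol
Conditions: HC≡CLi·H2NCH2CH2NH2 (1.5 equiv), DMSO, rt; then H2O
Reagents that add atoms: lithium acetylide (ethylenediamine complex), [Li]C#C
Why: Regioselective SN2 opening of the terminal epoxide at its CH2 carbon by the acetylide (epoxide alkynylation) introduces C1 and the two alkyne carbons that become C10 and C9, again without touching the stereocentre.

**Step 3**
Reactants: 4 (4S)-6,6-dimethyloct-7-en-1-yn-4-ol
Product: 5 (5R)-5-chloro-3,3-dimethyloct-1-en-7-yne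
Conditions: PPh3, N-chlorosuccinimide, THF, 0 → 40 °C
Reagents that add atoms: N-chlorosuccinimide, ClN1C(=O)CCC1=O
Why: Appel-type chlorination in which the alkoxyphosphonium ion formed from PPh3 and N-chlorosuccinimide is displaced by chloride in an SN2 step, so the carbinol centre is inverted and the C2–Cl stereocentre of the target is set (S alcohol to R chloride).

**Step 4**
Reactants: 5 (5R)-5-chloro-3,3-dimethyloct-1-en-7-yne
Product: 7 methyl (2E,5R)-5-chloro-3,7,7-trimethylnona-2,8-dienoate, via alkenylalane 6 (not isolated)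
Conditions: Me3Al (2 equiv), Cp2ZrCl2 (0.2 equiv), CH2Cl2, 0 °C → rt; then ClCO2Me, 0 °C; then 1 M HCl
Reagents that add atoms: trimethylaluminium, C[Al](C)C; methyl chloroformate, COC(Cl)=O
Why: Zirconium-catalysed Negishi carboalumination adds CH3 and Al syn across the terminal alkyne (CH3 to the internal carbon) and alkenylalane 6 is acylated with retention by the chloroformate, so the trisubstituted enoate should form as the (E) isomer that later gives the cis relation of angular methyl and C9 side chain.

**Step 5**
Reactants: 8 3-[(tert-butyldimethylsilyl)oxy]propanal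
Product: 9 5-[(tert-butyldimethylsilyl)oxy]pent-1-en-3-ol (racemic)
Conditions: CH2=CHMgBr, THF, −78 → 0 °C; then H2O
Reagents that add atoms: vinylmagnesium bromide, C=C[Mg]Br
Why: Grignard 1,2-addition of the vinyl group to the aldehyde; the racemic carbinol centre is removed again in step 6.

**Step 6**
Reactants: 9 5-[(tert-butyldimethylsilyl)oxy]pent-1-en-3-ol
Product: 10 5-[(tert-butyldimethylsilyl)oxy]pent-1-en-3-one
Conditions: Dess–Martin periodinane, CH2Cl2, 0 °C → rt
Reagents that add atoms: none
Why: Dess–Martin oxidation of the secondary allylic alcohol under neutral conditions gives the polymerisation-prone vinyl ketone, which is used at once.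

**Step 7**
Reactants: 7 methyl (2E,5R)-5-chloro-3,7,7-trimethylnona-2,8-dienoate; 10 5-[(tert-butyldimethylsilyl)oxy]pent-1-en-3-one
Product: 11 methyl (2E,5R,8E)-12-[(tert-butyldimethylsilyl)oxy]-5-chloro-3,7,7-trimethyl-10-oxododeca-2,8-dienoate
Conditions: 10 (3 equiv), second-generation Hoveyda–Grubbs catalyst [RuCl2(H2IMes)(=CH-C6H4-2-O-i-Pr)] (5 mol %), CH2Cl2, 40 °C
Reagents that add atoms: none
Why: Olefin cross-metathesis in which the neopentyl-type terminal olefin of 7 cannot homodimerise and the trisubstituted enoate is inert, so exchange with the excess electron-poor vinyl ketone should give the (E)-enone under thermodynamic control.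

**Step 8**
Reactants: 11 methyl (2E,5R,8E)-12-[(tert-butyldimethylsilyl)oxy]-5-chloro-3,7,7-trimethyl-10-oxododeca-2,8-dienoate
Product: 12 methyl (2E,5R,8E,10Z)-10,12-bis[(tert-butyldimethylsilyl)oxy]-5-chloro-3,7,7-trimethyldodeca-2,8,10-trienoate
Conditions: TBSOTf (1.3 equiv), Et3N (2.5 equiv), CH2Cl2, −78 → 0 °C
Reagents that add atoms: tert-butyldimethylsilyl trifluoromethanesulfonate, CC(C)(C)[Si](C)(C)OS(=O)(=O)C(F)(F)F
Why: Soft enolisation (silyl triflate and amine base) can only occur towards C8 because C4 is quaternary, and the (Z)-silyl enol ether that this method gives places the CH2OTBS arm on the outside of the s-cis diene, while the ester is untouched.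

**Step 9**
Reactants: 12 methyl (2E,5R,8E,10Z)-10,12-bis[(tert-butyldimethylsilyl)oxy]-5-chloro-3,7,7-trimethyldodeca-2,8,10-trienoate
Product: 13 methyl 2α-chloro-7,17-bis[(tert-butyldimethylsilyl)oxy]-12,13,14,15,16-pentanorlabd-6-en-11-oate (trans-fused; 8β-CH2OTBS, 9β-CO2Me)
Conditions: toluene (0.01 M), 2,6-di-tert-butyl-4-methylphenol (0.1 equiv), 185 °C, sealed tube, base-washed glass
Reagents that add atoms: none
Why: Thermal, concerted suprafacial [4+2] cycloaddition in which the 2-silyloxydiene C5=C6–C7(OTBS)=C8 adds across the (E)-C9=C10 enoate; because C10 and C5 are joined by the four-atom tether C1–C4 only the fused mode is possible, so the ring-fusion bond C5–C10 and the bond C8–C9 are made in the same event. The closest known reaction type is the type 1 intramolecular Diels–Alder reaction of 1,7,9-decatrienoates that carry a 2-silyloxy diene, a standard entry to decalone enol ethers. Ring A closes as the six-membered tether ring through the new C5–C10 bond in a chair-like array, and ring B is the cyclohexene of the cycloadduct, closed through C5–C10 and C8–C9 in the boat-like [4+2] array. C9 and C10 follow from the (E) dienophile (angular CH3 and CO2Me cis), the trans relation of C5–H and C10–CH3 from the anti transition state of the (E)-C5=C6 diene with the ester endo, C8 from the (Z) enol ether (erased in step 13), and the absolute sense of all of them from C2, whose chlorine should sit equatorial on the chair tether because the axial alternative is 1,3-diaxial to the axial C4 methyl and to the C10 methyl. The step needs anti over syn (trans- over cis-fused) and one diene face: the syn transition state must place C9 with its ester in the axial site that faces the axial C4 methyl, whereas the anti one puts only the C10 methyl there, and the face is fixed by the equatorial chlorine. Regiochemistry is enforced by the tether although it opposes the electronic preference of diene and enoate, which is why heat and not a Lewis acid is used; the gem-dimethyl group at C4 (Thorpe–Ingold effect) and the raised diene HOMO should make up for the β,β-disubstituted dienophile.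

**Step 10**
Reactants: 13 methyl 2α-chloro-7,17-bis[(tert-butyldimethylsilyl)oxy]-12,13,14,15,16-pentanorlabd-6-en-11-oate
Product: 14 2α-chloro-7,17-bis[(tert-butyldimethylsilyl)oxy]-12,13,14,15,16-pentanorlabd-6-en-11-al
Conditions: i-Bu2AlH (1.2 equiv), CH2Cl2, −78 °C; then MeOH, aq. potassium sodium tartrate
Reagents that add atoms: none
Why: Partial reduction of an ester with i-Bu2AlH, in which the tetrahedral aluminium hemiacetal of this hindered ester should be stable at −78 °C and collapse to the aldehyde only on work-up, while silyl enol ether, silyl ether and alkyl chloride are inert to the hydride.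

**Step 11**
Reactants: 14 2α-chloro-7,17-bis[(tert-butyldimethylsilyl)oxy]-12,13,14,15,16-pentanorlabd-6-en-11-al
Product: 15 2α-chloro-12-methoxy-7,17-bis[(tert-butyldimethylsilyl)oxy]-13,14,15,16-tetranorlabda-6,11-diene (11E/Z mixture)
Conditions: MeOCH2PPh3Cl (3 equiv), KN(SiMe3)2 (2.8 equiv), THF, 0 °C; then 14, 0 °C → rt
Reagents that add atoms: (methoxymethyl)triphenylphosphonium chloride, COC[P+](c1ccccc1)(c1ccccc1)c1ccccc1.[Cl-]
Why: Wittig methoxymethylenation, which tolerates hindered aldehydes, adds C12 as a masked aldehyde, while the silyl enol ether keeps the C7 carbonyl protected and the equatorial chloride has no anti-periplanar hydrogen for elimination.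

**Step 12**
Reactants: 15 2α-chloro-12-methoxy-7,17-bis[(tert-butyldimethylsilyl)oxy]-13,14,15,16-tetranorlabda-6,11-diene
Product: 16 2α-chloro-17-hydroxy-12-methoxy-13,14,15,16-tetranorlabd-11-en-7-one (8β-CH2OH)
Conditions: Bu4NF (3 equiv), AcOH (3 equiv), THF, 0 °C → rt
Reagents that add atoms: none
Why: Fluoride-mediated desilylation cleaves the silyl enol ether (ketonisation by protonation at C6) and the primary silyl ether, and the acetic acid buffer should prevent retro-aldol loss of formaldehyde and leave the methyl enol ether intact.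

**Step 13**
Reactants: 16 2α-chloro-17-hydroxy-12-methoxy-13,14,15,16-tetranorlabd-11-en-7-one
Product: 18 2α-chloro-12-methoxy-13,14,15,16-tetranorlabda-8(17),11-dien-7-one, via mesylate 17 (not isolated)
Conditions: MeSO2Cl (1.5 equiv), Et3N (4 equiv), CH2Cl2, 0 °C → rt
Reagents that add atoms: none
Why: Mesylation of the primary alcohol and E1cB elimination of methanesulfonate through the C7 enolate (dehydration of a β-hydroxy ketone) should give the exocyclic enone, which also removes the provisional stereocentre at C8.

**Step 14**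
Reactants: 18 2α-chloro-12-methoxy-13,14,15,16-tetranorlabda-8(17),11-dien-7-one
Product: 19 2α-chloro-12-methoxy-13,14,15,16-tetranorlabda-8(17),11-dien-7β-ol
Conditions: NaBH4, CeCl3·7H2O, MeOH, −78 °C
Reagents that add atoms: none
Why: Luche reduction, in which the cerium-activated borohydride reduces the enone carbonyl in 1,2-fashion by axial attack from the unhindered α-face of the chair (opposite to the axial C10 methyl), so the new C7 hydroxyl should be equatorial (7β).

**Step 15**
Reactants: 19 2α-chloro-12-methoxy-13,14,15,16-tetranorlabda-8(17),11-dien-7β-ol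
Product: 20 7β-acetoxy-2α-chloro-12-methoxy-13,14,15,16-tetranorlabda-8(17),11-diene
Conditions: Ac2O, pyridine, 4-(dimethylamino)pyridine (cat.), CH2Cl2, 0 °C → rt
Reagents that add atoms: acetic anhydride, CC(=O)OC(C)=O
Why: Acylation of the secondary allylic alcohol with acetic anhydride under nucleophilic catalysis installs the acetate with retention at C7.

**Step 16**
Reactants: 20 7β-acetoxy-2α-chloro-12-methoxy-13,14,15,16-tetranorlabda-8(17),11-diene
Product: 21 7β-acetoxy-2α-chloro-13,14,15,16-tetranorlabd-8(17)-en-12-al
Conditions: 1 M HCl (aq.), THF, 0 °C → rt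
Reagents that add atoms: water, O
Why: Acid-catalysed hydrolysis of the methyl enol ether (protonation at C11, addition of water, loss of methanol) releases the homologated aldehyde under conditions mild enough for the allylic acetate, the exocyclic alkene and the chloride.

**Step 17**
Reactants: 22 maleimide
Product: 23 3-(triphenyl-λ5-phosphanylidene)pyrrolidine-2,5-dione
Conditions: PPh3, acetone, reflux
Reagents that add atoms: triphenylphosphine, c1ccc(cc1)P(c1ccccc1)c1ccccc1
Why: Conjugate (phospha-Michael) addition of the phosphine to maleimide followed by proton transfer gives the stabilised, isolable phosphorus ylide.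

**Step 18**
Reactants: 21 7β-acetoxy-2α-chloro-13,14,15,16-tetranorlabd-8(17)-en-12-al; 23 3-(triphenyl-λ5-phosphanylidene)pyrrolidine-2,5-dione
Product: 24 target CNP0220384.1, the (E)-3-alkylidenepyrrolidine-2,5-dione whose alkylidene carbon is C12 of the 7β-acetoxy-2α-chloro-labd-8(17)-ene unit
Conditions: toluene, 70 °C
Reagents that add atoms: none
Why: Wittig olefination with a stabilised imide ylide reacts only with the aldehyde under neutral conditions and should give the (E)-alkylidene succinimide (C11 trans to the C16 carbonyl) through the reversible, thermodynamically controlled oxaphosphetane pathway typical of stabilised ylides.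

**Compound list**

1 | (R)-epichlorohydrin, (2R)-2-(chloromethyl)oxirane | ClC[C@H]1CO1 | starting material
2 | (2R)-1-chloro-4,4-dimethylhex-5-en-2-ol (as magnesium alkoxide, not isolated) | C=CC(C)(C)C[C@@H](O)CCl | intermediate
3 | (2R)-2-(2,2-dimethylbut-3-en-1-yl)oxirane | C=CC(C)(C)C[C@@H]1CO1 | intermediate
4 | (4S)-6,6-dimethyloct-7-en-1-yn-4-ol | C=CC(C)(C)C[C@@H](O)CC#C | intermediate
5 | (5R)-5-chloro-3,3-dimethyloct-1-en-7-yne | C=CC(C)(C)C[C@H](Cl)CC#C | intermediate
6 | dimethyl[(1E,4S)-4-chloro-2,6,6-trimethylocta-1,7-dien-1-yl]alumane (not isolated) | C=CC(C)(C)C[C@H](Cl)C/C(C)=C/[Al](C)C | intermediate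
7 | methyl (2E,5R)-5-chloro-3,7,7-trimethylnona-2,8-dienoate | COC(=O)/C=C(\C)C[C@@H](Cl)CC(C)(C)C=C | intermediate
8 | 3-[(tert-butyldimethylsilyl)oxy]propanal | O=CCCO[Si](C)(C)C(C)(C)C | starting material
9 | 5-[(tert-butyldimethylsilyl)oxy]pent-1-en-3-ol (racemic) | C=CC(O)CCO[Si](C)(C)C(C)(C)C | intermediate
10 | 5-[(tert-butyldimethylsilyl)oxy]pent-1-en-3-one | C=CC(=O)CCO[Si](C)(C)C(C)(C)C | intermediate
11 | methyl (2E,5R,8E)-12-[(tert-butyldimethylsilyl)oxy]-5-chloro-3,7,7-trimethyl-10-oxododeca-2,8-dienoate | COC(=O)/C=C(\C)C[C@@H](Cl)CC(C)(C)/C=C/C(=O)CCO[Si](C)(C)C(C)(C)C | intermediate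
12 | methyl (2E,5R,8E,10Z)-10,12-bis[(tert-butyldimethylsilyl)oxy]-5-chloro-3,7,7-trimethyldodeca-2,8,10-trienoate | COC(=O)/C=C(\C)C[C@@H](Cl)CC(C)(C)/C=C/C(O[Si](C)(C)C(C)(C)C)=C/CO[Si](C)(C)C(C)(C)C | intermediate
13 | methyl 2α-chloro-7,17-bis[(tert-butyldimethylsilyl)oxy]-12,13,14,15,16-pentanorlabd-6-en-11-oate (8β-CH2OTBS) | [C@H]1(CO[Si](C)(C)C(C)(C)C)C(O[Si](C)(C)C(C)(C)C)=C[C@H]2C(C)(C)C[C@H](Cl)C[C@]2(C)[C@H]1C(=O)OC | intermediate
14 | 2α-chloro-7,17-bis[(tert-butyldimethylsilyl)oxy]-12,13,14,15,16-pentanorlabd-6-en-11-al (8β-CH2OTBS) | [C@H]1(CO[Si](C)(C)C(C)(C)C)C(O[Si](C)(C)C(C)(C)C)=C[C@H]2C(C)(C)C[C@H](Cl)C[C@]2(C)[C@H]1C=O | intermediate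
15 | 2α-chloro-12-methoxy-7,17-bis[(tert-butyldimethylsilyl)oxy]-13,14,15,16-tetranorlabda-6,11-diene (11E/Z mixture, enol ether geometry left open) | [C@H]1(CO[Si](C)(C)C(C)(C)C)C(O[Si](C)(C)C(C)(C)C)=C[C@H]2C(C)(C)C[C@H](Cl)C[C@]2(C)[C@H]1C=COC | intermediate
16 | 2α-chloro-17-hydroxy-12-methoxy-13,14,15,16-tetranorlabd-11-en-7-one (8β-CH2OH) | OC[C@H]1C(=O)C[C@H]2C(C)(C)C[C@H](Cl)C[C@]2(C)[C@H]1C=COC | intermediate
17 | 17-methanesulfonate of 16 (not isolated) | CS(=O)(=O)OC[C@H]1C(=O)C[C@H]2C(C)(C)C[C@H](Cl)C[C@]2(C)[C@H]1C=COC | intermediate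
18 | 2α-chloro-12-methoxy-13,14,15,16-tetranorlabda-8(17),11-dien-7-one | C=C1C(=O)C[C@H]2C(C)(C)C[C@H](Cl)C[C@]2(C)[C@H]1C=COC | intermediate
19 | 2α-chloro-12-methoxy-13,14,15,16-tetranorlabda-8(17),11-dien-7β-ol | C=C1[C@@H](O)C[C@H]2C(C)(C)C[C@H](Cl)C[C@]2(C)[C@H]1C=COC | intermediate
20 | 7β-acetoxy-2α-chloro-12-methoxy-13,14,15,16-tetranorlabda-8(17),11-diene | C=C1[C@@H](OC(C)=O)C[C@H]2C(C)(C)C[C@H](Cl)C[C@]2(C)[C@H]1C=COC | intermediate
21 | 7β-acetoxy-2α-chloro-13,14,15,16-tetranorlabd-8(17)-en-12-al | C=C1[C@@H](OC(C)=O)C[C@H]2C(C)(C)C[C@H](Cl)C[C@]2(C)[C@H]1CC=O | intermediate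
22 | maleimide | O=C1C=CC(=O)N1 | starting material
23 | 3-(triphenyl-λ5-phosphanylidene)pyrrolidine-2,5-dione | O=C1CC(=P(c2ccccc2)(c2ccccc2)c2ccccc2)C(=O)N1 | intermediate
24 | CNP0220384.1, (12E)-7β-acetoxy-2α-chlorolabda-8(17),12-diene with C13–C16 as a succinimide ring (C15(=O)–NH–C16(=O)) | C=C1[C@@H](OC(C)=O)C[C@H]2C(C)(C)C[C@H](Cl)C[C@]2(C)[C@H]1C/C=C1\CC(=O)NC1=O | target

**Step count**

Total step count: 18. Longest linear sequence: 15 (steps 1–4, 7–16 and 18).

**Steps most likely to fail**

Step 9 (cycloaddition). The syn transition state may compete with the anti one and give cis-fused material, and the slow reaction of the β,β-disubstituted dienophile at 185 °C may allow thermal loss of the silyl enol ether before ring closure. The fallback sets out from 12 and comes back at 14. The ester of 12 is reduced with i-Bu2AlH (2.5 equiv, CH2Cl2, −78 °C) to the allylic alcohol (2E,5R,8E,10Z)-10,12-bis[(tert-butyldimethylsilyl)oxy]-5-chloro-3,7,7-trimethyldodeca-2,8,10-trien-1-ol F1, which is oxidised with MnO2 (CH2Cl2, rt) to the enal (2E,5R,8E,10Z)-10,12-bis[(tert-butyldimethylsilyl)oxy]-5-chloro-3,7,7-trimethyldodeca-2,8,10-trienal F2. F2 is then cyclised under Lewis-acid activation (Me2AlCl, CH2Cl2, −78 → −20 °C); the aluminium-bound formyl group strongly prefers the endo position, which is the anti (trans-fused) transition state, and the reaction should run far below the temperature of the thermal variant. This gives aldehyde 14 directly.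

Step 1 (reverse prenylation of epichlorohydrin). The allylic Grignard reagent may attack through its primary terminus, magnesium halide may open the epoxide, and direct displacement of chloride would erode the enantiomeric purity. The fallback sets out from 1 and comes back at 3. Lithiated isobutyronitrile (LiN(i-Pr)2, THF, −78 °C → rt) opens the epoxide of 1 at its CH2 carbon and the alkoxide recloses with loss of chloride to give 2,2-dimethyl-3-[(2R)-oxiran-2-yl]propanenitrile F3. Reduction with i-Bu2AlH (toluene, −78 °C, aqueous work-up) gives 2,2-dimethyl-3-[(2R)-oxiran-2-yl]propanal F4, and Wittig methylenation (Ph3PCH3Br, KOt-Bu, THF, 0 °C) gives epoxide 3.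

Step 10 (partial reduction). The hindered ester may resist the hydride at −78 °C, and at higher temperature the aluminium hemiacetal may collapse early so that over-reduction to the alcohol sets in. The fallback sets out from 13 and comes back at 14. Exhaustive reduction (i-Bu2AlH, 3 equiv, CH2Cl2, −78 → 0 °C) gives the primary alcohol 2α-chloro-7,17-bis[(tert-butyldimethylsilyl)oxy]-12,13,14,15,16-pentanorlabd-6-en-11-ol F5. Parikh–Doering oxidation (SO3·pyridine, DMSO, Et3N, 0 °C), which leaves the silyl enol ether untouched, then gives 14.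

**Further compounds**

F1 | step 9 | (2E,5R,8E,10Z)-10,12-bis[(tert-butyldimethylsilyl)oxy]-5-chloro-3,7,7-trimethyldodeca-2,8,10-trien-1-ol | OC/C=C(\C)C[C@@H](Cl)CC(C)(C)/C=C/C(O[Si](C)(C)C(C)(C)C)=C/CO[Si](C)(C)C(C)(C)C
F2 | step 9 | (2E,5R,8E,10Z)-10,12-bis[(tert-butyldimethylsilyl)oxy]-5-chloro-3,7,7-trimethyldodeca-2,8,10-trienal | O=C/C=C(\C)C[C@@H](Cl)CC(C)(C)/C=C/C(O[Si](C)(C)C(C)(C)C)=C/CO[Si](C)(C)C(C)(C)C
F3 | step 1 | 2,2-dimethyl-3-[(2R)-oxiran-2-yl]propanenitrile | N#CC(C)(C)C[C@@H]1CO1
F4 | step 1 | 2,2-dimethyl-3-[(2R)-oxiran-2-yl]propanal | O=CC(C)(C)C[C@@H]1CO1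
F5 | step 10 | 2α-chloro-7,17-bis[(tert-butyldimethylsilyl)oxy]-12,13,14,15,16-pentanorlabd-6-en-11-ol (8β-CH2OTBS) | [C@H]1(CO[Si](C)(C)C(C)(C)C)C(O[Si](C)(C)C(C)(C)C)=C[C@H]2C(C)(C)C[C@H](Cl)C[C@]2(C)[C@H]1CO
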